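Two ways out.

| flask | substrate | reagent in the second phase | remark | time | volume of the second phase over the first |
|---|---|---|---|---|---|
| noon | 22 mM | 12 mM | run made earlier |  |  |
| dusk | 22 mM | 46 mM | run made earlier |  |  |
| dawn | 11 mM | 23.1 mM | run made earlier |  |  |
| flask | 22 mM | 23.1 mM |  | 25 min | 0.50 |

| run | time / min | target / % | substrate / % |
|---|---|---|---|
| noon | 2.00 | 2.7 | 63.6 |
| noon | 3.00 | 4.6 | 53.1 |
| noon | 5.00 | 7.9 | 39.6 |
| noon | 8.00 | 12.3 | 24.0 |
| noon | 10.0 | 17.0 | 21.3 |
| noon | 15.0 | 20.5 | 11.7 |
| noon | 25.0 | 26.5 | 5.7 |
| dusk | 4.00 | 23.1 | 34.5 |
| dusk | 8.00 | 41.4 | 12.1 |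
| dusk | 10.0 | 47.8 | 4.2 |
| dusk | 15.0 | 49.5 | 0 |
| dusk | 20.0 | 50.1 | 0.4 |
| dusk | 25.0 | 48.7 | 0 |
| dawn | 2.00 | 7.0 | 74.8 |
| dawn | 6.00 | 27.4 | 37.2 |
| dawn | 12.0 | 47.7 | 11.8 |
| dawn | 20.0 | 57.0 | 2.8 |
| dawn | 25.0 | 57.6 | 0 |

(scatter of a reading: 1 percentage point)

- in the second phase: reagent in the second phase; everything else is in the first
- charges count per volume of the first phase; a concentration in a rate is the amount of a species over the volume of its own phase; every rate counts per litre of the first phase
- the numbers in the tables scatter with a standard deviation of 1 percentage point
- the earlier runs hold the two phases in the same ratio of volumes as the flask asked about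

* target at 25 min, in percent of the substrate charged
* part of the substrate charged that has reacted at 25 min

Where does substrate go? Partly to target, partly somewhere unseen: at 2.00 min the noon run has lost 33.7% of its charge to no visible peak.

What order is that loss? The dawn run, charged with half as much, loses 18.2% by the same time, about half the noon share, so I read it as second order in substrate.

How large? Between 2.00 min and 5.00 min the noon run loses 1.38 mM min⁻¹ this way, at a mean substrate of 11.4 mM.

And the target way? The dawn run has the flask's reagent, and between 2.00 min and 6.00 min it turns substrate into target with a pseudo-first-order constant of 0.0911 min⁻¹.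

So what sets the order? Substrate itself. Setting the two speeds equal gives 8.51 mM, the crossover substrate: at this reagent charge, substrate above it goes mainly by the second-order way, and below it mainly to target. The flask starts at 22 mM, above it.

What yield follows? Integrating, the crossover over the charge, times the natural logarithm of one plus the charge over the crossover, gives 49.4%.

Is the constant constant? No: the first 2.00 min of the dawn run gives 0.0400 min⁻¹, lower, and the stretch from 12.0 min to 20.0 min gives 0.159 min⁻¹, higher. So my figure is an estimate from the middle of the course, not a bound; for the dawn run it gives 64.2% against a reading of 57.6%, which lies under it. I therefore commit to target under 49.4% in the flask, with hardly any substrate left, as in the dawn run at 25.0 min.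

The forecast, lower than my estimate, gives 39% target and 99% reacted, holding that “Substrate loss tracks substrate squared”.

The flask gives 39.5% target and 99.2% reacted, 9.9 percentage points under my estimate.

    reagent in the reaction phase ⇌ reagent in the second phase, rate k1*([reagent in the reaction phase] - [reagent in the second phase]/K1) per volume of the first phase (partition coefficient = 1.00, kL = 0.0370 min⁻¹)
    substrate + reagent in the reaction phase → target (k = 28.0 L mol⁻¹ min⁻¹)
    target ⇌ isomer of the product (K = 0.120, k = 0.00210 min⁻¹)
    2 substrate → self-condensation product (k = 5.80 L mol⁻¹ min⁻¹)

In the flask, half of the self-condensation turnover up to 25 min is done by 1.68 min, and half of the target step's by 6.59 min, much later. By 12.5 min the self-condensation product stands at 57.9% and stays there, against 32.4% target.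

The neighbour charged with 5.5 mM starts below the crossover, and the same reckoning gives an estimate of 77.1%. It gives 73.7% target, with 99.7% reacted.

Readings and results come from a simulation for an exercise, and the scatter is random.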